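**Plan**

1. Cuts (germacrane numbering: C1 epoxide CH, C2=C3, C4(Me)=C5, C6–O, C7, C8–O, C9, C10 epoxide C with Me, C11–C13 lactone carbons). First the C8–O acyl bond, then C11=C13, the lactone O6–C12 bond and C7–C11. Next C2=C3 goes back to CH2–CH2, the oxirane to the E C1=C10 alkene, and O8 to silicon. Last, C8–C9 is cut while C1–C6 is re-joined.
2. Enabling feature: the Z C4=C5 alkene, the oxygen on C6 and the trans oxirane (an E C1=C10 alkene one oxidation step higher). These are the marks left when a cyclohexene ring C1–C6, carrying a C7=C8 arm on the carbinol carbon C6 and a C9=C10 arm on C1, opens by a [3,3] shift to the ten-membered carbocycle.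
3. Forward order: the six-membered ring comes from (S)-limonene, and the ten-membered ring grows out of it by four-carbon expansion (step 5). The oxirane (step 8), C2=C3 (steps 9 and 10), the γ-lactone ring (steps 11 and 12), the exocyclic methylene (step 13) and the side chain (step 17) follow.
4. Stereochemistry: the limonene centre (= C1) directs the alkenyl addition at C6 and is then traded for C8 through a chair transition state. After Si to O exchange with retention, O8 relays the information three times: a lithium bridge O6/O8 sets C7, a hydrogen-bonded conformer sets the 1β,10α oxirane, and boron-bound O8 sets the 6α alcohol. Both centres of the acid come from a Katsuki–Sharpless epoxidation.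
5. Design points: silicon carries a benzyl group so that fluoride, not an electrophile, unmasks it. It is oxidised directly after the expansion, because an equatorial C8 silyl group would hold the (rapidly inverting) ring in the conformer that shows the wrong faces of C7 and C1=C10.

Key step: step 5

Remark: α/β follow the usual germacranolide drawing (H7 α). Read this way the target is 1β,10α-epoxy, 6α-O, 7β-C11, 8β-O (1R,6R,7R,8R,10R), trans-fused at C6/C7 and 2Z,4Z. Its ester is the (2S,3R)-epoxide of tiglic acid, with the two methyl groups cis.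

**Route**

Step 1
Reactants: 1 (S)-limonene
Product: 2 (R)-isopiperitenone [(6R)-3-methyl-6-(prop-1-en-2-yl)cyclohex-2-en-1-one]
Conditions: Cr(CO)6 (0.3 equiv), t-BuOOH, MeCN, reflux
Reagents that add atoms: tert-butyl hydroperoxide, CC(C)(C)OO
Why: Chromium-catalysed allylic oxidation turns a ring allylic CH2 into C=O under neutral conditions, so the centre next to the new ketone is not epimerised and the isopropenyl alkene is not drawn into conjugation, while carvone from attack at the other ring methylene is removed by chromatography.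

Step 2
Reactants: 3 benzyl(chloro)dimethylsilane; 4 ethynylmagnesium bromide
Product: 5 benzyl(ethynyl)dimethylsilane
Conditions: THF, 0 °C to rt
Reagents that add atoms: none
Why: Nucleophilic substitution at silicon by an alkynyl Grignard reagent gives a silane whose benzyl group tolerates organolithiums and KH yet is cleaved by fluoride, whereas a phenyl group would need acid, bromine or mercury salts that a cyclodeca-1(10),4-dienone does not survive.

Step 3
Reactants: 5 benzyl(ethynyl)dimethylsilane
Product: 7 benzyl[(E)-2-iodoethenyl]dimethylsilane, via alkenylzirconocene 6 (not isolated)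
Conditions: Cp2Zr(H)Cl, THF, rt; then I2, 0 °C
Reagents that add atoms: iodine, [I][I]; zirconocene chloride hydride, [H][Zr](Cl)(C1C=CC=C1)C1C=CC=C1 (metal fragment of 6 only)
Why: Hydrozirconation is a syn addition that places zirconium on the unhindered terminal carbon, and iodinolysis of the C–Zr bond proceeds with retention, which fixes the E geometry needed later for an equatorial silyl group.

Step 4
Reactants: 7 benzyl[(E)-2-iodoethenyl]dimethylsilane; 2 (R)-isopiperitenone
Product: 9 (1R,6R)-1-{(E)-2-[benzyl(dimethyl)silyl]ethenyl}-3-methyl-6-(prop-1-en-2-yl)cyclohex-2-en-1-ol, via alkenyllithium 8 (not isolated)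
Conditions: t-BuLi (2 equiv), Et2O, −78 °C; then 2, −78 °C; H2O
Reagents that add atoms: tert-butyllithium, [Li]C(C)(C)C (lithium of 8 only)
Why: Lithium–iodine exchange keeps the E geometry, and the alkenyllithium adds 1,2 to the enone faster than it enolises it, approaching the carbonyl face opposite the neighbouring isopropenyl group, which sets the carbinol centre (1R) with the two alkenyl arms trans.

Step 5
Reactants: 9 (1R,6R)-1-{(E)-2-[benzyl(dimethyl)silyl]ethenyl}-3-methyl-6-(prop-1-en-2-yl)cyclohex-2-en-1-ol
Product: 12 (2Z,6E,9R)-9-[benzyl(dimethyl)silyl]-3,7-dimethylcyclodeca-2,6-dien-1-one (germacrane numbering: 6-oxo 1(10)E 4Z 8R), via potassium alkoxide 10 (not isolated), via potassium enolate 11 (not isolated)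
Conditions: KH, 18-crown-6, THF, 0 °C to rt; then AcOH, THF, −78 °C
Reagents that add atoms: potassium hydride, [H-].[K+] (potassium of 10 and 11 only)
Why: KH with 18-crown-6 gives the loosely paired alkoxide 10, whose charge weakens the doubly allylic C1–C6 bond, so that the [3,3] shift (anionic oxy-Cope rearrangement of a 1,2-dialkenylcyclohexanol, the classical entry to cyclodec-5-enones) should run at or below room temperature and is made irreversible by formation of enolate 11. The ten-membered ring is not closed end to end but arises by four-carbon ring expansion, C8–C9 forming as C1–C6 breaks within a chair array C8–C7–C6–C1–C10–C9. With the alkenyl arms trans, both cyclohexene bonds (C6–C5 and C1–C2) and the E silyl group sit equatorially in that chair, which gives E C1=C10, leaves the ring-locked Z C4=C5 untouched and places O6 cis to C8 in the enolate. C8 is the only new stereocentre: the face of C8 that meets C9 is fixed by the C1 configuration (consumed in the step) and by the E geometry of the vinylsilane, so (1R,6R)-9 should give the 8R ketone. The step needs chair over boat and this diene pair over the alternative C9=C10/C4=C5 pair, and the substrate secures both because the trans arrangement makes the boat eclipsed and the equatorial isopropenyl group cannot reach C4. Silicon cannot leave from the β-position of enolate 11 as an alkoxy group could, and the cold acetic acid quench avoids Z to E or deconjugative drift of the enone.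

Step 6
Reactants: 12 (2Z,6E,9R)-9-[benzyl(dimethyl)silyl]-3,7-dimethylcyclodeca-2,6-dien-1-one
Product: 14 (2Z,6E,9R)-9-hydroxy-3,7-dimethylcyclodeca-2,6-dien-1-one (8β-hydroxy ketone), via silanol 13 (not isolated)
Conditions: TBAF, THF, 0 °C; then H2O2 (30%), KHCO3, MeOH–THF, rt
Reagents that add atoms: hydrogen peroxide, OO (O8); water, O (oxygen of silanol 13 only)
Why: Tamao–Fleming oxidation, in which fluoride removes the benzyl group as toluene without acid or electrophile, and basic peroxide then moves C8 from silicon to oxygen with retention, so 8R is kept and the strained E alkene and the hindered β,β-disubstituted enone are left alone.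

Step 7
Reactants: 14 (2Z,6E,9R)-9-hydroxy-3,7-dimethylcyclodeca-2,6-dien-1-one; 15 tert-butyl bromoacetate
Product: 17 tert-butyl (1(10)E,4Z,7R,8R)-8-hydroxy-6-oxo-13-norgermacra-1(10),4-dien-12-oate (β-CH2CO2t-Bu on C7 and β-OH on C8), via dilithio dianion 16 (not isolated)
Conditions: LDA (2.2 equiv), THF–DMPU, −78 °C; 15, −78 to −40 °C; AcOH
Reagents that add atoms: lithium diisopropylamide, [Li+].CC(C)[N-]C(C)C (lithium of 16 only)
Why: Fráter–Seebach-type alkylation of a β-oxido enolate, in which lithium bridges O6 and O8 (syn-diaxial on the chair-like C6–C7–C8–C9–C10–C1 half-ring) so that C9 stands on the inner face of the enolate and the bromoacetate can enter only from the periphery, anti to C9, placing C11 β (7R, anti to O8 in the zigzag sense as in acyclic cases), while the oxide cannot be eliminated and the tert-butyl ester resists the neighbouring alkoxide.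

Step 8
Reactants: 17 tert-butyl (1(10)E,4Z,7R,8R)-8-hydroxy-6-oxo-13-norgermacra-1(10),4-dien-12-oate
Product: 18 tert-butyl (1R,4Z,7R,8R,10R)-1,10-epoxy-8-hydroxy-6-oxo-13-norgermacr-4-en-12-oate
Conditions: mCPBA, NaHCO3, CH2Cl2, −20 °C
Reagents that add atoms: 3-chloroperbenzoic acid, OOC(=O)c1cccc(Cl)c1
Why: Prilezhaev epoxidation of the strained, electron-rich E C1=C10 alkene is far faster than attack on the enone, and since the O8–H···O6 hydrogen bond and the equatorial acetate arm hold the half-ring chair that turns C14 to the β face, the peracid reaches only the outer face, which should give the 1β,10α (1R,10R) oxirane.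

Step 9
Reactants: 18 tert-butyl (1R,4Z,7R,8R,10R)-1,10-epoxy-8-hydroxy-6-oxo-13-norgermacr-4-en-12-oate
Product: 19 tert-butyl (1R,7R,8R,10R)-1,10-epoxy-6,8-bis(trimethylsilyloxy)-13-norgermacra-3,5-dien-12-oate (both ring alkenes cis within the ring)
Conditions: TMSOTf, Et3N, CH2Cl2, −78 to −30 °C; used crude
Reagents that add atoms: trimethylsilyl triflate, C[Si](C)(C)OS(=O)(=O)C(F)(F)F
Why: Soft enolisation with a silyl triflate and an amine, which turns β,β-disubstituted enones into the thermodynamic linear dienol ether, should take a C3 proton because the fully substituted and flanked C7–H is poorly placed and esters are not enolised under these conditions, while O8 is capped in the same operation and the low temperature is meant to spare the oxirane and the tert-butyl ester.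

Step 10
Reactants: 19 tert-butyl (1R,7R,8R,10R)-1,10-epoxy-6,8-bis(trimethylsilyloxy)-13-norgermacra-3,5-dien-12-oate
Product: 21 tert-butyl (1R,2Z,4Z,7R,8R,10R)-1,10-epoxy-8-hydroxy-6-oxo-13-norgermacra-2,4-dien-12-oate, via silyloxy dienone 20 (not isolated)
Conditions: Pd(OAc)2 (1.1 equiv), MeCN, rt; then citric acid (cat.), MeOH, 0 °C
Reagents that add atoms: none
Why: Saegusa–Ito oxidation, in which divalent palladium binds the terminal carbon (C3) of the dienol ether and syn β-hydride elimination of a C2 hydrogen gives the linear dienone, the ring holding the diene s-cis so that C4=C5 returns as Z and the gauche C1–C2–C3–C4 segment inherited from the cyclohexene giving Z C2=C3, after which mild methanolysis frees O8.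

Step 11
Reactants: 21 tert-butyl (1R,2Z,4Z,7R,8R,10R)-1,10-epoxy-8-hydroxy-6-oxo-13-norgermacra-2,4-dien-12-oate
Product: 22 tert-butyl (1R,2Z,4Z,6R,7R,8R,10R)-1,10-epoxy-6,8-dihydroxy-13-norgermacra-2,4-dien-12-oate (6α,8β-diol)
Conditions: Me4NBH(OAc)3, MeCN–AcOH, −40 °C
Reagents that add atoms: none
Why: Evans–Saksena reduction, in which O8 replaces an acetate on boron and the bound hydride is passed to the axial β position of C6, 1,3-syn to axial O8, so that the new hydroxyl ends equatorial and α (6R, 1,3-anti diol), only the carbonyl carbon is attacked because delivery is intramolecular, and the low temperature is meant to keep the vinyl oxirane intact in the acetic acid medium.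

Step 12
Reactants: 22 tert-butyl (1R,2Z,4Z,6R,7R,8R,10R)-1,10-epoxy-6,8-dihydroxy-13-norgermacra-2,4-dien-12-oate
Product: 23 (1R,2Z,4Z,6R,7R,8R,10R)-1,10-epoxy-8-hydroxy-13-norgermacra-2,4-dien-12,6-olide
Conditions: KOt-Bu (0.2 equiv), THF, 0 °C
Reagents that add atoms: none
Why: Alkoxide-catalysed lactonisation, in which O6 and the acetate arm, both equatorial on neighbouring carbons, close to the trans-fused γ-lactone typical of 8β-hydroxy-6,12-germacranolides, and because acyl transfer between O6 and O8 is reversible under these conditions the more stable 6,12-olide should collect while tert-butoxide is regenerated.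

Step 13
Reactants: 23 (1R,2Z,4Z,6R,7R,8R,10R)-1,10-epoxy-8-hydroxy-13-norgermacra-2,4-dien-12,6-olide
Product: 26 (1R,2Z,4Z,6R,7R,8R,10R)-1,10-epoxy-8-hydroxygermacra-2,4,11(13)-trien-12,6-olide, via Mannich base 24 (not isolated), via methiodide 25 (not isolated)
Conditions: LDA (3 equiv), THF, −78 °C; CH2=NMe2+ I−, −78 to 0 °C; H2O; then MeI, MeOH, rt; then NaHCO3 aq, CH2Cl2
Reagents that add atoms: N,N-dimethylmethyleneiminium iodide, C=[N+](C)C.[I-] (C13); iodomethane, IC (N-methyl of 25 only)
Why: Eschenmoser methylenation, in which the lactone enolate (the O8 alkoxide rides along) undergoes a Mannich reaction at C11 from the face of H7, and quaternisation followed by Hofmann-type elimination gives the exocyclic alkene, so the transient C11 centre disappears again.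

Step 14
Reactants: 27 tiglic acid
Product: 28 (E)-2-methylbut-2-en-1-ol
Conditions: LiAlH4, Et2O, 0 °C
Reagents that add atoms: none
Why: Hydride reduction of the acid to the allylic alcohol leaves the trisubstituted alkene and its E geometry untouched.

Step 15
Reactants: 28 (E)-2-methylbut-2-en-1-ol
Product: 29 [(2R,3R)-2,3-dimethyloxiran-2-yl]methanol
Conditions: Ti(OiPr)4 (cat.), D-(−)-diethyl tartrate (cat.), t-BuOOH, 4 Å MS, CH2Cl2, −20 °C
Reagents that add atoms: tert-butyl hydroperoxide, CC(C)(C)OO
Why: Katsuki–Sharpless asymmetric epoxidation, in which the D-(−)-tartrate catalyst delivers oxygen to the face opposite to the one that gives (2S,3S)-epoxy alcohols from E allylic alcohols with the L-(+)-ester, setting both centres (2R,3R) while the E alkene fixes the cis relation of the methyl groups.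

Step 16
Reactants: 29 [(2R,3R)-2,3-dimethyloxiran-2-yl]methanol
Product: 31 (2S,3R)-2,3-dimethyloxirane-2-carboxylic acid, via epoxy aldehyde 30 (not isolated)
Conditions: RuCl3 (cat.), NaIO4, CCl4–MeCN–H2O, rt
Reagents that add atoms: water, O
Why: Ruthenium tetroxide oxidation of a 2,3-epoxy alcohol to the glycidic acid proceeds through the aldehyde hydrate without touching the oxirane, and the change of the C2 descriptor from R to S only reflects the higher rank of the carboxyl group.

Step 17
Reactants: 26 (1R,2Z,4Z,6R,7R,8R,10R)-1,10-epoxy-8-hydroxygermacra-2,4,11(13)-trien-12,6-olide; 31 (2S,3R)-2,3-dimethyloxirane-2-carboxylic acid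
Product: 33 target CNP0122107.1, via mixed anhydride 32 (not isolated)
Conditions: 2,4,6-trichlorobenzoyl chloride, Et3N, THF, rt; then 26, DMAP, toluene, rt
Reagents that add atoms: 2,4,6-trichlorobenzoyl chloride, O=C(Cl)c1c(Cl)cc(Cl)cc1Cl (aroyl part of 32 only)
Why: Yamaguchi esterification acylates the hindered axial 8β-hydroxyl without breaking the C8–O bond, the acid has no α-hydrogen so neither of its centres can epimerise, and the conditions are mild enough for both oxiranes and the α-methylene lactone.

**Compound list**

1 | (S)-limonene | CC1=CC[C@H](CC1)C(=C)C | starting material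
2 | (R)-isopiperitenone, (6R)-3-methyl-6-(prop-1-en-2-yl)cyclohex-2-en-1-one | O=C1C=C(C)CC[C@@H]1C(C)=C | intermediate
3 | benzyl(chloro)dimethylsilane | C[Si](C)(Cl)Cc1ccccc1 | starting material
4 | ethynylmagnesium bromide | C#C[Mg]Br | starting material
5 | benzyl(ethynyl)dimethylsilane | C#C[Si](C)(C)Cc1ccccc1 | intermediate
6 | chloro{(E)-2-[benzyl(dimethyl)silyl]ethenyl}zirconocene, formed in the flask (cyclopentadienyl rings drawn σ-bonded) | Cl[Zr](C1C=CC=C1)(C1C=CC=C1)/C=C/[Si](C)(C)Cc1ccccc1 | intermediate
7 | benzyl[(E)-2-iodoethenyl]dimethylsilane | I/C=C/[Si](C)(C)Cc1ccccc1 | intermediate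
8 | (E)-2-[benzyl(dimethyl)silyl]ethenyllithium, formed in the flask | [Li]/C=C/[Si](C)(C)Cc1ccccc1 | intermediate
9 | (1R,6R)-1-{(E)-2-[benzyl(dimethyl)silyl]ethenyl}-3-methyl-6-(prop-1-en-2-yl)cyclohex-2-en-1-ol (alkenyl arms trans) | O[C@]1(/C=C/[Si](C)(C)Cc2ccccc2)C=C(C)CC[C@@H]1C(C)=C | intermediate
10 | potassium alkoxide of 9, formed in the flask | [K+].[O-][C@]1(/C=C/[Si](C)(C)Cc2ccccc2)C=C(C)CC[C@@H]1C(C)=C | intermediate
11 | potassium C6–C7 enolate of 12 (O6 cis to C8), formed in the flask | [K+].[O-]/C1=C\[C@H]([Si](C)(C)Cc2ccccc2)C/C(C)=C/CC/C(C)=C\1 | intermediate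
12 | (2Z,6E,9R)-9-[benzyl(dimethyl)silyl]-3,7-dimethylcyclodeca-2,6-dien-1-one | O=C1/C=C(C)\CC/C=C(C)/C[C@@H]([Si](C)(C)Cc2ccccc2)C1 | intermediate
13 | (2Z,6E,9R)-9-[hydroxy(dimethyl)silyl]-3,7-dimethylcyclodeca-2,6-dien-1-one, formed in the flask | O=C1/C=C(C)\CC/C=C(C)/C[C@@H]([Si](C)(C)O)C1 | intermediate
14 | (2Z,6E,9R)-9-hydroxy-3,7-dimethylcyclodeca-2,6-dien-1-one | O=C1/C=C(C)\CC/C=C(C)/C[C@@H](O)C1 | intermediate
15 | tert-butyl bromoacetate | CC(C)(C)OC(=O)CBr | starting material
16 | dilithio O6,O8-dianion of 14 (C6–C7 enolate, O6 cis to C8), formed in the flask | [Li+].[Li+].[O-]/C1=C\[C@H]([O-])C/C(C)=C/CC/C(C)=C\1 | intermediate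
17 | tert-butyl (1(10)E,4Z,7R,8R)-8-hydroxy-6-oxo-13-norgermacra-1(10),4-dien-12-oate | O=C1/C=C(C)\CC/C=C(C)/C[C@@H](O)[C@H]1CC(=O)OC(C)(C)C | intermediate
18 | tert-butyl (1R,4Z,7R,8R,10R)-1,10-epoxy-8-hydroxy-6-oxo-13-norgermacr-4-en-12-oate | O=C1/C=C(C)\CC[C@H]2O[C@]2(C)C[C@@H](O)[C@H]1CC(=O)OC(C)(C)C | intermediate
19 | tert-butyl (1R,7R,8R,10R)-1,10-epoxy-6,8-bis(trimethylsilyloxy)-13-norgermacra-3,5-dien-12-oate | C[Si](C)(C)O/C1=C/C(C)=C\C[C@H]2O[C@]2(C)C[C@@H](O[Si](C)(C)C)[C@H]1CC(=O)OC(C)(C)C | intermediate
20 | 8-O-trimethylsilyl ether of 21, formed in the flask | O=C1/C=C(C)\C=C/[C@H]2O[C@]2(C)C[C@@H](O[Si](C)(C)C)[C@H]1CC(=O)OC(C)(C)C | intermediate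
21 | tert-butyl (1R,2Z,4Z,7R,8R,10R)-1,10-epoxy-8-hydroxy-6-oxo-13-norgermacra-2,4-dien-12-oate | O=C1/C=C(C)\C=C/[C@H]2O[C@]2(C)C[C@@H](O)[C@H]1CC(=O)OC(C)(C)C | intermediate
22 | tert-butyl (1R,2Z,4Z,6R,7R,8R,10R)-1,10-epoxy-6,8-dihydroxy-13-norgermacra-2,4-dien-12-oate | O[C@@H]1/C=C(C)\C=C/[C@H]2O[C@]2(C)C[C@@H](O)[C@H]1CC(=O)OC(C)(C)C | intermediate
23 | (1R,2Z,4Z,6R,7R,8R,10R)-1,10-epoxy-8-hydroxy-13-norgermacra-2,4-dien-12,6-olide | C1C(=O)O[C@@H]2/C=C(C)\C=C/[C@H]3O[C@]3(C)C[C@@H](O)[C@@H]12 | intermediate
24 | (11R)-11-(dimethylaminomethyl) derivative of 23 (aminomethyl group cis to H7), formed in the flask | CN(C)C[C@@H]1C(=O)O[C@@H]2/C=C(C)\C=C/[C@H]3O[C@]3(C)C[C@@H](O)[C@@H]12 | intermediate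
25 | N-methyl iodide salt of 24, formed in the flask | [I-].C[N+](C)(C)C[C@@H]1C(=O)O[C@@H]2/C=C(C)\C=C/[C@H]3O[C@]3(C)C[C@@H](O)[C@@H]12 | intermediate
26 | (1R,2Z,4Z,6R,7R,8R,10R)-1,10-epoxy-8-hydroxygermacra-2,4,11(13)-trien-12,6-olide | C=C1C(=O)O[C@@H]2/C=C(C)\C=C/[C@H]3O[C@]3(C)C[C@@H](O)[C@@H]12 | intermediate
27 | tiglic acid | C/C=C(\C)C(=O)O | starting material
28 | (E)-2-methylbut-2-en-1-ol | C/C=C(\C)CO | intermediate
29 | [(2R,3R)-2,3-dimethyloxiran-2-yl]methanol | OC[C@@]1(C)O[C@@H]1C | intermediate
30 | (2S,3R)-2,3-dimethyloxirane-2-carbaldehyde, formed in the flask | O=C[C@@]1(C)O[C@@H]1C | intermediate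
31 | (2S,3R)-2,3-dimethyloxirane-2-carboxylic acid | OC(=O)[C@@]1(C)O[C@@H]1C | intermediate
32 | (2S,3R)-2,3-dimethyloxirane-2-carboxylic 2,4,6-trichlorobenzoic anhydride, formed in the flask | O=C(OC(=O)c1c(Cl)cc(Cl)cc1Cl)[C@@]2(C)O[C@@H]2C | intermediate
33 | CNP0122107.1, (1R,2Z,4Z,6R,7R,8R,10R)-1,10-epoxy-8-[(2S,3R)-2,3-dimethyloxirane-2-carbonyloxy]germacra-2,4,11(13)-trien-12,6-olide | C=C1C(=O)O[C@@H]2/C=C(C)\C=C/[C@H]3O[C@]3(C)C[C@@H](OC(=O)[C@@]3(C)O[C@@H]3C)[C@@H]12 | target

**Step count**

Total steps: 17. Longest linear sequence: 13 steps (from 3 through steps 2 to 13 and step 17). From limonene the sequence is 12 steps.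

**Steps most likely to fail**

1. Step 9 (soft enolisation toward C3).
- What may go wrong: proton loss may occur at C7, giving a cross-conjugated enol ether and erosion of the C7 configuration, or at the C15 methyl group. The enone is twisted in the ring, which lowers the acidity at C3. The silyl triflate may also open the trisubstituted oxirane or cleave the tert-butyl ester.
- Fallback (from 18, back at 21): no enol derivative is made. O8 is capped (TESCl, imidazole, DMF) to give the 8-O-triethylsilyl ether of 18 F1. After epoxidation the only allylic C–H bonds left are those at C3 and C15, so Wohl–Ziegler bromination (NBS, dibenzoyl peroxide cat., PhCF3, light) should favour the secondary position and give the 3-bromo enone F2 as a mixture at C3. Loss of HBr toward C2, the only neighbouring carbon that bears hydrogen (DBU, toluene), gives the 8-O-triethylsilyl dienone F3. Citric acid in MeOH then releases 21.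

2. Step 7 (alkylation of the β-oxido enolate).
- What may go wrong: the neighbouring oxide slows deprotonation at C7, so LDA may instead take a γ-proton (C3 or C15) and alkylation would then occur at C5. The mono-alkoxide may open the ring by retro-aldol cleavage before the second deprotonation. DMPU may loosen the lithium bridge and lower the facial selectivity.
- Fallback (from 9, back at 17): enolate 11, which the ring expansion forms regiospecifically, is alkylated in the same flask with 15 at −78 °C. Peripheral attack on the conformer with equatorial silicon should give the 7R silyl keto ester F4, which is epimeric at C7. Deprotonation at C7 (LiHMDS, THF, −78 °C) and kinetic protonation from the periphery by a hindered phenol pushes the acetate arm into the axial site and should give the 7S silyl keto ester F5. Oxidation as in step 6 (TBAF; H2O2, KHCO3) converts F5 into 17.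

3. Step 11 (hydroxyl-delivered reduction in acetic acid).
- What may go wrong: acid-promoted opening or transannular capture of the vinyl oxirane, slow exchange at boron with competing undirected hydride attack, and conjugate reduction of the dienone.
- Fallback (from 21, back at 23): an Evans–Tishchenko reduction. SmI2 (cat.) is premixed with acetaldehyde (THF, −10 °C). It transfers hydride within the O8 hemiacetal under neutral conditions, with the same 1,3-anti sense, and gives the 8-O-acetyl 6α-alcohol F6 with O8 already differentiated. K2CO3 in MeOH then removes the acetate and closes O6 onto the ester to give 23.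

**Further compounds**

F1 | step 9 | tert-butyl (1R,4Z,7R,8R,10R)-1,10-epoxy-6-oxo-8-(triethylsilyloxy)-13-norgermacr-4-en-12-oate | O=C1/C=C(C)\CC[C@H]2O[C@]2(C)C[C@@H](O[Si](CC)(CC)CC)[C@H]1CC(=O)OC(C)(C)C
F2 | step 9 | tert-butyl (1R,4Z,7R,8R,10R)-3-bromo-1,10-epoxy-6-oxo-8-(triethylsilyloxy)-13-norgermacr-4-en-12-oate (both C3 epimers) | O=C1/C=C(C)\C(Br)C[C@H]2O[C@]2(C)C[C@@H](O[Si](CC)(CC)CC)[C@H]1CC(=O)OC(C)(C)C
F3 | step 9 | tert-butyl (1R,2Z,4Z,7R,8R,10R)-1,10-epoxy-6-oxo-8-(triethylsilyloxy)-13-norgermacra-2,4-dien-12-oate | O=C1/C=C(C)\C=C/[C@H]2O[C@]2(C)C[C@@H](O[Si](CC)(CC)CC)[C@H]1CC(=O)OC(C)(C)C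
F4 | step 7 | tert-butyl (1(10)E,4Z)-8β-[benzyl(dimethyl)silyl]-6-oxo-13-norgermacra-1(10),4-dien-12-oate with the acetate arm α on C7 | O=C1/C=C(C)\CC/C=C(C)/C[C@@H]([Si](C)(C)Cc2ccccc2)[C@@H]1CC(=O)OC(C)(C)C
F5 | step 7 | tert-butyl (1(10)E,4Z)-8β-[benzyl(dimethyl)silyl]-6-oxo-13-norgermacra-1(10),4-dien-12-oate with the acetate arm β on C7 | O=C1/C=C(C)\CC/C=C(C)/C[C@@H]([Si](C)(C)Cc2ccccc2)[C@H]1CC(=O)OC(C)(C)C
F6 | step 11 | tert-butyl (1R,2Z,4Z,6R,7S,8R,10R)-8-acetoxy-1,10-epoxy-6-hydroxy-13-norgermacra-2,4-dien-12-oate | O[C@@H]1/C=C(C)\C=C/[C@H]2O[C@]2(C)C[C@@H](OC(C)=O)[C@H]1CC(=O)OC(C)(C)C
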